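I had no way to read a chain length off the red run: it showed E and X, not the number of chains.

in all of them: E 12 mM (fed, over 6.0 min)

| charge | J | remark | time |
|---|---|---|---|
| red | 0.30 mM | run made earlier |  |
| flask | 0.60 mM |  | 10 h |

- red (time / h: X / %, E / %): 0.667: 2.8, 96.2; 1.33: 7.4, 94.3; 2.00: 13.2, 87.5; 2.50: 19.0, 82.1; 3.00: 21.2, 76.1

(scatter of a reading: 1 percentage point)

- the average divides the monomer in chains by the number of chains begun, living and dead together
- the analysis behind the earlier runs scatters by 1 percentage point, standard deviation
- the earlier runs do not show the number of chains; that part of a forecast is a guess
- no earlier run changes the charge of J; that part of a forecast is a guess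

- whether the average number of monomer units in a chain (chains begun, living or dead) reaches 60 by 10 h (yes / no)
- average number of monomer units in a chain (chains begun, living or dead) at 10 h

So I followed one J molecule to its fork, where it either began a chain or went some other way. Call the chance of beginning s, the initiator efficiency. The givens then fold into B, the units of E charged per J charged:

B = [E] charged / [J] charged = 12 mM / 0.60 mM = 20.0

The average length is x, the fraction of the charge standing as X, times B, divided by s. But B alone could not answer, since x was still open. From E in the red run I read a pace:

ln(87.5% / 76.1%) / 1.00 h = 0.140 h⁻¹

Held unchanged, which is a guess for the doubled J, and with all E lost taken to stand as X, this gave x = 75.2% for the flask at 10 h. So a length of 60 in the flask needed s below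

x · B / 60 = 0.251

The red run could not show s. Yet X in the red run read 2.8% at 0.667 h and gained 8 percentage points in the last 1.00 h, so chains seemed to be starting late, and a J that waits can go the other way. I guessed yes.

The forecast differed, saying no and 17, with “I assume every J starts a chain”. The flask gave yes and 77.2.

    E + J → Z + X (k = 0.00600 M⁻¹ s⁻¹)
    E + Z → X + Z, rate k2*[Z]*[E] (k = 0.470 M⁻¹ s⁻¹)
    2 J → L (k = 0.530 M⁻¹ s⁻¹)
    X → Q (k = 2.00 × 10⁻⁶ s⁻¹)

The length of 60 was passed at 5.88 h. At 10.0 h X stood at 79.9%, which B turns into 16.0 units per J charged. Dividing by the average leaves s = 0.207, the chains begun by then per J charged, with 2.28% of the J still standing; this s is lower than my line. The other branch of the fork stood in the flask as L, two J going at each turn, at 0.231 mM.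

The earlier runs and the new flask come from a simulation for an exercise; noise was put on by code.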